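Readings and results are calculated with made-up constants; the scatter is artificial.

Two questions are asked of this flask, both about r = c(Z)/c(J), one early and one late.

| flask | X | remark | time |
|---|---|---|---|
| Thursday's | 6 mM | run made earlier |  |
| Saturday's | 9 mM | run made earlier |  |
| flask | 12 mM |  | 2.5 d |

| run | time / d | Z / % | J / % |
|---|---|---|---|
| Thursday's | 0.250 | 4.9 | 20.6 |
| Thursday's | 0.417 | 8.0 | 26.4 |
| Thursday's | 0.625 | 10.8 | 33.2 |
| Thursday's | 1.04 | 16.1 | 43.3 |
| Thursday's | 1.67 | 22.6 | 53.1 |
| Thursday's | 3.00 | 28.2 | 64.3 |
| Saturday's | 0.208 | 3.7 | 18.2 |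
| Saturday's | 0.625 | 10.9 | 33.0 |
| Saturday's | 1.04 | 16.2 | 43.0 |
| Saturday's | 1.67 | 22.8 | 53.6 |
| Saturday's | 2.50 | 26.7 | 60.5 |
| Saturday's | 3.00 | 27.7 | 63.1 |

(each reading ± 0.5 percentage points)

* ratio of Z to J at 20 min
* ratio of Z to J at 2.5 d



- At 0.625 d, Thursday's run at c(X) = 6 mM gives Z 10.8% and J 33.2%, and Saturday's at 9 mM gives 10.9% and 33.0%. The percentages agree within the scatter, so we carry the same curves over to the flask at 12 mM.
- We read two things from these curves. The plateau of r is 0.439 at 3.00 d in Thursday's run, and r already reads 0.238 at 0.250 d, about half of that plateau.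
- So we carry one quantity: the half-rise time 0.250 d, read in Thursday's run, the time r takes to reach about half its plateau. Any time is then counted in half-rise times.
- The first extreme version has J and Z exchanging at once, which is thermodynamic control: r equals 0.439 at every moment.
- The second has Z only starting to grow out of J, so r climbs from zero on a straight line through the half mark. Then r = plateau × t/(2 × half-rise time).
- We expect the real flask to start near the line and end near the plateau. Now 20 min is 0.0556 half-rise times, far shorter than one, so we commit to the line, 0.0122. And 2.5 d is 10.0 half-rise times, so we commit to the plateau, 0.439.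
- The forecast gave 0.09 and 0.44, holding that at the early time “J is poorly constrained”, and its early value stands above our line.
- The flask gives 0.0108 and 0.437.

    X → Q (k = 0.00920 /min)
    Q → J (k = 0.0280 /min)
    X ⇌ E (K = 14.0, k = 0.0700 /min)
    J ⇌ Z (K = 0.450, k = 0.00140 /min)

- Our line of 0.0122 stands above the flask's early ratio, by a factor of 1.13. The neighbouring flask is charged with 3.0 mM of X instead of 12 mM, at the same times, so the count is again 0.0556 and 10.0 half-rise times, and the reckoning again gives 0.0122 and 0.439. That flask gives 0.0108 and 0.437, with J at 60.8% and Z at 26.6% of its charge at 2.50 d.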